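The reading time of 2.5 h was the first item of the meeting, which had to rank flasks that differ in the D charged and agree in G (11 mM) and X (11.0 mM).

in all of them: G 11 mM
- epsilon: D 17 mM; X 11 mM; run made earlier
- zeta: D 58 mM; X 11 mM; run made earlier
- alpha: D 240 mM; X 11 mM; run made earlier
- south: D 120 mM; X 11.0 mM; time 2.5 h
- west: D 15.0 mM; X 11.0 mM; time 2.5 h
- north: D 44.0 mM; X 11.0 mM; time 2.5 h
- south-east: D 80.0 mM; X 11.0 mM; time 2.5 h
- north-west: D 200 mM; X 11.0 mM; time 2.5 h

| run | time / min | L / % |
|---|---|---|
| epsilon | 20.0 | 0 |
| epsilon | 40.0 | 0.2 |
| epsilon | 60.0 | 1.4 |
| epsilon | 80.0 | 1.3 |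
| epsilon | 120 | 2.4 |
| zeta | 8.00 | 0.6 |
| zeta | 15.0 | 2.6 |
| zeta | 30.0 | 4.7 |
| zeta | 60.0 | 5.7 |
| zeta | 120 | 8.4 |
| alpha | 8.00 | 5.2 |
| alpha | 15.0 | 6.8 |
| alpha | 30.0 | 14.6 |
| alpha | 60.0 | 21.6 |
| alpha | 120 | 30.6 |

(readings scatter by 1 percentage point)



1. the flasks put in order of amount of L, in percent of the G charged, best first, at 2.5 h (south / west / north / south-east / north-west)
2. the same order at 20 h (south / west / north / south-east / north-west)
3. the amount of L, in percent of the G charged of the flask you put first, at 2.5 h
4. the amount of L, in percent of the G charged of the flask you put last, at 2.5 h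

The first speaker reported that L at the last reading, taken per molar of D charged as a fraction of the G charged, stands at 1.45 M⁻¹ in the zeta run and 1.28 M⁻¹ in the alpha run, and argued that with a scatter of 1 percentage point the two may be read as one proportion to D. The second speaker objected that L does not grow steadily, since in the alpha run the gain from 60.0 min to 120 min is 0.417 of what the first 60.0 min brought. Reading the curve as a rise to a plateau, the speaker put the time constant τ, the crossing at which the line of the initial rate meets the plateau, at 68.5 min. The chair drew the meeting's own reckoning from this: the alpha readings give a plateau w of 1.54 M⁻¹, in the same measure, and the time of reading lies 2.19 time constants out, past the crossing, with 88.8% of the rise done. The reach ρ, the fraction of the G charged turned into L per molar of D charged by the reading time, with G and X as charged here, is therefore 1.37 M⁻¹. The meeting so expected the order of the D charged, with north-west at 27.4% and west at 2.05%, and the same order at 20 h, with north-west near its plateau of 30.9%.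

The forecast ranks north-west > south > south-east > north > west at 2.5 h and north-west > south > south-east > north > west at 20 h and gives 29% and 2.3%, a little above the meeting's figures, reading the bend as “something dying or being inhibited”.

The flasks give north-west > south > south-east > north > west at 2.5 h and north-west > south > south-east > north > west at 20 h, with 28.4% in north-west and 2.42% in west at 2.5 h.

    2 G ⇌ E, settled at all times (K = 190 M⁻¹)
    G + D → L (k = 3.40 M⁻¹ h⁻¹)
    G + X → Z (k = 70.0 M⁻¹ h⁻¹)
    D → J (k = 0.460 h⁻¹)

North-west at 28.4% stands above the 27.4% that ρ gave, and it has not come to rest at 2.50 h, with 30.9% of its D, 18.0% of G unbound and 13.6% of G held as E still there. At 25.0 h north-west holds 33.7% of L, with D at 0% and unbound G at 0.0719%, so 15.7% of that L came after 2.5 h, against the 11.2% that τ left open. West moves from 2.42% at 2.5 h to 3.10% at 25.0 h, with D then at 0% and unbound G at 4.71%.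

On the neighbour that is north-west with 80 mM of D, ρ gives 11.0%, and the computed flask holds 12.4%.

The numbers in the tables are simulated for an exercise, noise included.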